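**Retrosynthetic overview**
1. The (E)-enone C=C is disconnected by Claisen–Schmidt condensation into the ring A methyl ketone 11 and the ring B aldehyde 17. Aldehyde 17 comes from 4-hydroxybenzaldehyde by O-propargylation and thermal rearrangement, which closes the pyran of ring B.
2. Structural feature: in the dihydrofuran fused to ring A, the ring oxygen O1 is bonded to the stereogenic C2(H), which carries the exocyclic C(CH3)2OH. The same atoms arranged as O1–C(CH3)2–C3(H)OH form a 3-hydroxy-2,2-dimethylchroman, so the two units are constitutional isomers related by a 1,2-shift of the aryloxy oxygen.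
3. The dihydrofuran carbinol 10 is therefore made by invertive ring contraction of the (3S)-chromanol 7: the ring oxygen participates through a bridged oxiranium ion and water is captured at the CMe2 carbon.
4. Chromanol 7 comes from 2,4-dihydroxyacetophenone and 3-methylbut-2-enal by way of the angular chromene, its MOM ether, (S,S)-(salen)MnCl epoxidation (which sets the only stereocentre) and benzylic hydrogenolysis.
5. Ring order: the pyran on ring A is formed first and then contracted to the dihydrofuran; the pyran on ring B is made separately; the enone is formed last.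

Key step: step 5

Remark on the chemistry: the (S,S)-(salen)MnCl catalyst is assumed to deliver oxygen to chromene 5 with the facial sense established for 2,2-dimethyl-2H-chromenes that lack a C5 substituent, giving the (3S,4S)-epoxide; if the opposite sense were found, the (R,R)-catalyst would be used.

**Route**

Step 1
Reactants: 1 2,4-dihydroxyacetophenone; 2 3-methylbut-2-enal
Product: 4 1-(5-hydroxy-2,2-dimethyl-2H-chromen-6-yl)ethanone, via quinone methide 3 (not isolated)
Conditions: pyridine, 140 °C (sealed tube)
Reagents that add atoms: none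
Why: Pyridine-mediated aldol-type condensation at the arene carbon between the two hydroxyls gives quinone methide 3, which closes by 6π-oxa-electrocyclisation through the oxygen para to the acetyl group (the ortho hydroxyl is held in the hydrogen bond to the ketone), a well-established chromenylation of this resorcinol that gives the angular chromene.

Step 2
Reactants: 4 1-(5-hydroxy-2,2-dimethyl-2H-chromen-6-yl)ethanone
Product: 5 1-[5-(methoxymethoxy)-2,2-dimethyl-2H-chromen-6-yl]ethanone
Conditions: NaH (1.05 equiv), MOMCl, DMF, 0 °C → rt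
Reagents that add atoms: chloromethyl methyl ether, COCCl
Why: Williamson-type O-alkylation of the sodium phenoxide; NaH is chosen because the phenol is hydrogen-bonded to the ketone, and one equivalent removes the phenolic proton (the most acidic site) before the methyl ketone is touched.

Step 3
Reactants: 5 1-[5-(methoxymethoxy)-2,2-dimethyl-2H-chromen-6-yl]ethanone
Product: 6 1-[(1aS,7bS)-7-(methoxymethoxy)-2,2-dimethyl-1a,7b-dihydro-2H-oxireno[2,3-c]chromen-6-yl]ethanone (the (3S,4S)-3,4-epoxide in chroman numbering)
Conditions: chloro[(S,S)-N,N'-bis(3,5-di-tert-butylsalicylidene)cyclohexane-1,2-diaminato]manganese, (S,S)-(salen)MnCl (5 mol %, trivalent manganese), mCPBA, NMO, CH2Cl2, −78 °C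
Reagents that add atoms: 3-chloroperbenzoic acid, OOC(=O)c1cccc(Cl)c1
Why: Jacobsen–Katsuki epoxidation, for which cis-disubstituted 2,2-dimethyl-2H-chromenes with an electron-withdrawing 6-substituent are among the best substrates; the (S,S)-ligand directs oxygen transfer to the face that gives the (3S,4S)-epoxide, and the anhydrous peracid/N-oxide protocol at −78 °C avoids the haloform cleavage that aqueous hypochlorite could cause at the methyl ketone.

Step 4
Reactants: 6 1-[(1aS,7bS)-7-(methoxymethoxy)-2,2-dimethyl-1a,7b-dihydro-2H-oxireno[2,3-c]chromen-6-yl]ethanone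
Product: 7 1-[(3S)-3-hydroxy-5-(methoxymethoxy)-2,2-dimethyl-3,4-dihydro-2H-chromen-6-yl]ethanone
Conditions: H2 (1 atm), 10% Pd/C, EtOAc, rt
Reagents that add atoms: none
Why: Palladium-catalysed hydrogenolysis cleaves only the benzylic C4–O bond of the epoxide, so the C3–O bond and its configuration are kept and the (3S)-alcohol results; the aryl ketone (conjugated with the para ring oxygen) and the MOM ether should survive at 1 atm and room temperature if the reaction is stopped when 6 is consumed.

Step 5
Reactants: 7 1-[(3S)-3-hydroxy-5-(methoxymethoxy)-2,2-dimethyl-3,4-dihydro-2H-chromen-6-yl]ethanone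
Product: 10 1-[(2R)-2-(2-hydroxypropan-2-yl)-4-(methoxymethoxy)-2,3-dihydro-1-benzofuran-5-yl]ethanone, via triflate 8 (not isolated), via oxiranium triflate 9 (not isolated)
Conditions: Tf2O (1.3 equiv), 2,6-lutidine (3 equiv), CH2Cl2, −78 → −40 °C; then THF–H2O (4:1), −40 °C → rt
Reagents that add atoms: water, O
Why: Proposed new method: O-triflation gives triflate 8, whose pseudo-equatorial C3–OTf bond lies antiperiplanar to the O1–C2 bond, so on warming in aqueous THF the ring oxygen should displace triflate from the rear and give the aryl-bridged oxiranium ion 9, which water opens at the CMe2 carbon with cleavage of the old O1–C2 bond. The net change is a 1,2-aryloxy shift that turns the six-membered pyran into the five-membered dihydrofuran; the new ring is closed by the 3-exo-tet formation of the O1–C3 bond and becomes the five-membered ether once the O1–CMe2 bond breaks. The closest known reaction type is the stereospecific contraction of tetrahydropyran-3-yl sulfonates to 2-(hydroxyalkyl)tetrahydrofurans through bicyclic oxonium ions. The new stereocentre (C2 of the dihydrofuran, the former C3) is under substrate control, because the intramolecular displacement is invertive and the CIP priorities are unchanged, so (3S)-7 should give (2R)-10. The step needs opening of 9 at the tertiary and not the secondary carbon, which the gem-dimethyl group secures by carrying the positive charge and the para-acetyl group supports by making the aryloxy oxygen the better leaving group from that carbon, while direct intermolecular substitution at the neopentyl-like C3 is too slow to compete. Excess water at low temperature is meant to capture the tertiary centre before proton loss to an isopropenyl group, and the methyl ketone and the MOM ether should not react with Tf2O/2,6-lutidine at these temperatures.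

Step 6
Reactants: 10 1-[(2R)-2-(2-hydroxypropan-2-yl)-4-(methoxymethoxy)-2,3-dihydro-1-benzofuran-5-yl]ethanone
Product: 11 1-[(2R)-4-hydroxy-2-(2-hydroxypropan-2-yl)-2,3-dihydro-1-benzofuran-5-yl]ethanone
Conditions: HCl (1 M aq., cat.), MeOH, rt → 40 °C
Reagents that add atoms: none
Why: Acid-catalysed acetal exchange with methanol; the MOM ether ortho to the carbonyl is especially labile, whereas the tertiary alcohol (its ionisation is disfavoured by the adjacent ring oxygen) and the stereocentre should not be affected.

Step 7
Reactants: 12 4-hydroxybenzaldehyde; 13 3-chloro-3-methylbut-1-yne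
Product: 14 4-[(2-methylbut-3-yn-2-yl)oxy]benzaldehyde
Conditions: CuCl2·2H2O (1 mol %), DBU, MeCN, 0 °C
Reagents that add atoms: none
Why: Copper-catalysed propargylic substitution of the tertiary propargylic chloride by the phenoxide, the standard preparation of aryl 1,1-dimethylpropargyl ethers, which works well for electron-poor phenols.

Step 8
Reactants: 14 4-[(2-methylbut-3-yn-2-yl)oxy]benzaldehyde
Product: 17 2,2-dimethyl-2H-chromene-6-carbaldehyde, via allenylphenol 15 (not isolated), via quinone methide 16 (not isolated)
Conditions: N,N-diethylaniline, 190 °C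
Reagents that add atoms: none
Why: Aromatic propargyl Claisen rearrangement to the ortho position and tautomerisation give allenylphenol 15, a 1,5-hydrogen shift gives quinone methide 16 and 6π-oxa-electrocyclisation closes the 2,2-dimethyl-2H-chromene, the usual thermal cascade of these ethers; the two ortho positions are equivalent.

Step 9
Reactants: 11 1-[(2R)-4-hydroxy-2-(2-hydroxypropan-2-yl)-2,3-dihydro-1-benzofuran-5-yl]ethanone; 17 2,2-dimethyl-2H-chromene-6-carbaldehyde
Product: 19 (2E)-3-(2,2-dimethyl-2H-chromen-6-yl)-1-[(2R)-4-hydroxy-2-(2-hydroxypropan-2-yl)-2,3-dihydro-1-benzofuran-5-yl]prop-2-en-1-one (CNP0302034.2), via aldol adduct 18 (not isolated)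
Conditions: KOH (50% aq.), EtOH, 0 °C → rt; then cold 1 M HCl to pH 5
Reagents that add atoms: none
Why: Claisen–Schmidt condensation, in which the potassium enolate of the methyl ketone adds to the non-enolisable aldehyde to give aldol 18, which dehydrates by E1cB to the conjugated (E)-enone (the thermodynamic geometry); the stereocentre at C2 of the dihydrofuran is remote from any acidic position and should not epimerise.

**Compound list**
1 | 2,4-dihydroxyacetophenone | CC(=O)c1ccc(O)cc1O | starting material
2 | 3-methylbut-2-enal | CC(C)=CC=O | starting material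
3 | (2Z)-4-acetyl-3-hydroxy-2-(3-methylbut-2-en-1-ylidene)cyclohexa-3,5-dien-1-one (quinone methide, not isolated) | CC(=O)C1=C(O)/C(=C/C=C(C)C)C(=O)C=C1 | intermediate
4 | 1-(5-hydroxy-2,2-dimethyl-2H-chromen-6-yl)ethanone | CC(=O)c1ccc2OC(C)(C)C=Cc2c1O | intermediate
5 | 1-[5-(methoxymethoxy)-2,2-dimethyl-2H-chromen-6-yl]ethanone | CC(=O)c1ccc2OC(C)(C)C=Cc2c1OCOC | intermediate
6 | 1-[(1aS,7bS)-7-(methoxymethoxy)-2,2-dimethyl-1a,7b-dihydro-2H-oxireno[2,3-c]chromen-6-yl]ethanone | CC(=O)c1ccc2OC(C)(C)[C@H]3O[C@H]3c2c1OCOC | intermediate
7 | 1-[(3S)-3-hydroxy-5-(methoxymethoxy)-2,2-dimethyl-3,4-dihydro-2H-chromen-6-yl]ethanone | CC(=O)c1ccc2OC(C)(C)[C@@H](O)Cc2c1OCOC | intermediate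
8 | (3S)-6-acetyl-5-(methoxymethoxy)-2,2-dimethyl-3,4-dihydro-2H-chromen-3-yl trifluoromethanesulfonate (not isolated) | CC(=O)c1ccc2OC(C)(C)[C@@H](OS(=O)(=O)C(F)(F)F)Cc2c1OCOC | intermediate
9 | aryl-bridged oxiranium triflate: the ring oxygen of 8 bonded to the arene carbon, to CMe2 and to the former C3 (now R), triflate counter-ion (not isolated) | CC(=O)c1ccc2c(c1OCOC)C[C@H]3[O+]2C3(C)C.[O-]S(=O)(=O)C(F)(F)F | intermediate
10 | 1-[(2R)-2-(2-hydroxypropan-2-yl)-4-(methoxymethoxy)-2,3-dihydro-1-benzofuran-5-yl]ethanone | CC(=O)c1ccc2c(c1OCOC)C[C@H](C(C)(C)O)O2 | intermediate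
11 | 1-[(2R)-4-hydroxy-2-(2-hydroxypropan-2-yl)-2,3-dihydro-1-benzofuran-5-yl]ethanone | CC(=O)c1ccc2c(c1O)C[C@H](C(C)(C)O)O2 | intermediate
12 | 4-hydroxybenzaldehyde | O=Cc1ccc(O)cc1 | starting material
13 | 3-chloro-3-methylbut-1-yne | CC(C)(Cl)C#C | starting material
14 | 4-[(2-methylbut-3-yn-2-yl)oxy]benzaldehyde | O=Cc1ccc(OC(C)(C)C#C)cc1 | intermediate
15 | 4-hydroxy-3-(3-methylbuta-1,2-dien-1-yl)benzaldehyde (not isolated) | O=Cc1ccc(O)c(C=C=C(C)C)c1 | intermediate
16 | (3Z)-3-(3-methylbut-2-en-1-ylidene)-4-oxocyclohexa-1,5-diene-1-carbaldehyde (quinone methide, not isolated) | O=CC1=C/C(=C/C=C(C)C)C(=O)C=C1 | intermediate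
17 | 2,2-dimethyl-2H-chromene-6-carbaldehyde | CC1(C)C=Cc2cc(C=O)ccc2O1 | intermediate
18 | 3-(2,2-dimethyl-2H-chromen-6-yl)-3-hydroxy-1-[(2R)-4-hydroxy-2-(2-hydroxypropan-2-yl)-2,3-dihydro-1-benzofuran-5-yl]propan-1-one (both carbinol epimers, not isolated) | CC1(C)C=Cc2cc(C(O)CC(=O)c3ccc4c(c3O)C[C@H](C(C)(C)O)O4)ccc2O1 | intermediate
19 | (2E)-3-(2,2-dimethyl-2H-chromen-6-yl)-1-[(2R)-4-hydroxy-2-(2-hydroxypropan-2-yl)-2,3-dihydro-1-benzofuran-5-yl]prop-2-en-1-one | CC1(C)C=Cc2cc(/C=C/C(=O)c3ccc4c(c3O)C[C@H](C(C)(C)O)O4)ccc2O1 | target

**Step count and risks**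
Total steps: 9. Longest linear sequence: 7 (steps 1–6 and 9); steps 7 and 8 make the ring B aldehyde in a side branch.

Steps most likely to fail:

1. Step 5 (proposed new method). The ring oxygen, made less nucleophilic by the para-acetyl group, may participate too slowly. In that case base-induced loss of triflic acid back to the chromene, proton loss from the ring-contracted cation to an isopropenyl group, or capture of water at C3 with overall retention could take over.
Fallback by known chemistry, setting out from 1 and returning at 10: 1 would be C-prenylated between the two hydroxyls with prenyl bromide in aqueous KOH to give 1-[2,4-dihydroxy-3-(3-methylbut-2-en-1-yl)phenyl]ethanone F1. The free, non-chelated hydroxyl would be silylated selectively (TIPSCl, imidazole, DMF) to give 1-[2-hydroxy-3-(3-methylbut-2-en-1-yl)-4-(triisopropylsilyloxy)phenyl]ethanone F2. The chelated phenol would then be protected (MOMCl, iPr2NEt, CH2Cl2, reflux) to give 1-[2-(methoxymethoxy)-3-(3-methylbut-2-en-1-yl)-4-(triisopropylsilyloxy)phenyl]ethanone F3. Shi epoxidation with the L-fructose-derived ketone (the enantiomer of the usual D-fructose-derived catalyst), Oxone (2KHSO5·KHSO4·K2SO4) and K2CO3 in MeCN–dimethoxymethane–water at 0 °C should give 1-[3-{[(2S)-3,3-dimethyloxiran-2-yl]methyl}-2-(methoxymethoxy)-4-(triisopropylsilyloxy)phenyl]ethanone F4. TBAF in THF would free the phenoxide para to the acetyl group, which opens the epoxide at its secondary carbon by 5-exo-tet attack with inversion and gives (2R)-10.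

2. Step 4. Over-reduction of the aryl ketone, or palladium-induced isomerisation of the epoxide to a ketone, may compete with clean benzylic C–O hydrogenolysis.
Fallback, setting out from 6 and returning at 7: ionic trans-opening of the epoxide at the benzylic carbon with LiBr/AcOH in THF would give 1-[(3R,4R)-4-bromo-3-hydroxy-5-(methoxymethoxy)-2,2-dimethyl-3,4-dihydro-2H-chromen-6-yl]ethanone F5. Radical debromination (Bu3SnH, AIBN, toluene, 80 °C) would remove the benzylic bromine without touching the ketone or the C3 carbinol and give 7.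

3. Step 9. Enolisation of the phenoxide-bearing ketone may be slow, and the 2'-hydroxychalcone may close by intramolecular oxa-Michael addition to the flavanone during long exposure to base or on acidification.
Fallback, setting out from 10 (step 6 is left out) and returning at 19: the MOM-protected ketone 10 would be condensed with 17 (KOH, EtOH, rt), which cannot form a flavanone, to give (2E)-3-(2,2-dimethyl-2H-chromen-6-yl)-1-[(2R)-2-(2-hydroxypropan-2-yl)-4-(methoxymethoxy)-2,3-dihydro-1-benzofuran-5-yl]prop-2-en-1-one F6. The chelation-labile MOM ether would then be removed last with dilute HCl in MeOH at room temperature to give 19.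

**Further compounds**
F1 | step 5 | 1-[2,4-dihydroxy-3-(3-methylbut-2-en-1-yl)phenyl]ethanone | CC(=O)c1ccc(O)c(CC=C(C)C)c1O
F2 | step 5 | 1-[2-hydroxy-3-(3-methylbut-2-en-1-yl)-4-(triisopropylsilyloxy)phenyl]ethanone | CC(=O)c1ccc(O[Si](C(C)C)(C(C)C)C(C)C)c(CC=C(C)C)c1O
F3 | step 5 | 1-[2-(methoxymethoxy)-3-(3-methylbut-2-en-1-yl)-4-(triisopropylsilyloxy)phenyl]ethanone | CC(=O)c1ccc(O[Si](C(C)C)(C(C)C)C(C)C)c(CC=C(C)C)c1OCOC
F4 | step 5 | 1-[3-{[(2S)-3,3-dimethyloxiran-2-yl]methyl}-2-(methoxymethoxy)-4-(triisopropylsilyloxy)phenyl]ethanone | CC(=O)c1ccc(O[Si](C(C)C)(C(C)C)C(C)C)c(C[C@@H]2OC2(C)C)c1OCOC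
F5 | step 4 | 1-[(3R,4R)-4-bromo-3-hydroxy-5-(methoxymethoxy)-2,2-dimethyl-3,4-dihydro-2H-chromen-6-yl]ethanone | CC(=O)c1ccc2OC(C)(C)[C@@H](O)[C@H](Br)c2c1OCOC
F6 | step 9 | (2E)-3-(2,2-dimethyl-2H-chromen-6-yl)-1-[(2R)-2-(2-hydroxypropan-2-yl)-4-(methoxymethoxy)-2,3-dihydro-1-benzofuran-5-yl]prop-2-en-1-one | CC1(C)C=Cc2cc(/C=C/C(=O)c3ccc4c(c3OCOC)C[C@H](C(C)(C)O)O4)ccc2O1
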